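**Retrosynthetic overview**
- The epoxide comes last, by nucleophilic epoxidation of the C9=C10 enone of a 14-membered cross-conjugated dienone acetate.
- The 14-membered carbocycle comes from a ring expansion. A vinyl anion on the C1 side chain attacks the lactone C=O of a bridged 12-membered C1–O–C11 lactone. This O→C acyl transfer forms C11–C12, and the released C1 alkoxide is trapped as the acetate.
- The (Z)-alkylidene-THF comes from transannular 5-exo-dig hydroalkoxylation of a 12-membered cycloalkyne lactone, which is itself closed by alkyne metathesis.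
- The diyne ester comes from a vinylogous Mukaiyama aldol (C7–C8) between a senecioate silyl dienolate and (S)-3-methylhex-4-ynal.
- Rings form in the order 12-membered lactone, THF, 14-membered carbocycle, epoxide.

Working numbering of the carbocycle: C1 = C(OAc)CH3, C2, C3=C4(O), C5(CH3), C6, C7(O), C8, C9(CH3), C10, C11(=O), C12(=CMe2), C13, C14. The oxygen bridge runs C4–O–C7. The target is 1R,3Z,5S,7R,9S,10R, with a trans epoxide and C5-CH3 trans to C8 on the THF ring.

Assumption: for the chiral catalysts in steps 3, 6 and 10, the enantiomer named is taken to give the drawn configuration; if the sense is opposite, the antipodal catalyst is used.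

**Step 1**
Reactants: 1 3-methylbuta-1,2-diene
Product: 3 1,2-dibromo-3-methylbut-2-ene, via tertiary allylic dibromide 2 (not isolated)
Conditions: Br2 (1.0 equiv), CH2Cl2, −78 °C → rt, 3 h
Reagents that add atoms: bromine, BrBr
Why: In this electrophilic bromination of an allene, Br+ adds to the central carbon and the kinetic tertiary allylic bromide 2 transposes at rt to the more stable primary allylic bromide 3 (tetrasubstituted alkene), with no stereocentre formed.

**Step 2**
Reactants: 3 1,2-dibromo-3-methylbut-2-ene; 4 acetone N,N-dimethylhydrazone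
Product: 7 5-bromo-6-methylhept-5-en-2-one, via lithio azaenolate 5 (not isolated), via alkylated hydrazone 6 (not isolated)
Conditions: 4, nBuLi, THF, 0 °C; 3, −78 → 0 °C; then 1 M aq HCl/pentane, rt
Reagents that add atoms: water, O
Why: In this Corey–Enders hydrazone alkylation, azaenolate 5 is cleanly monoalkylated by SN2 at the primary allylic bromide (the vinylic bromide is inert) and mild acid hydrolysis of 6 frees the methyl ketone.

**Step 3**
Reactants: 7 5-bromo-6-methylhept-5-en-2-one
Product: 8 (R)-2-(3-bromo-4-methylpent-3-en-1-yl)-2-methyloxirane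
Conditions: Me3S(O)I, NaH, THF, reflux (ylide); then 7, La-Li3-tris[(R)-binaphthoxide] 5 mol %, (2,4,6-(MeO)3C6H2)3P=O 5 mol %, 5 Å MS, THF, rt
Reagents that add atoms: trimethylsulfoxonium iodide, C[S+](C)(C)=O.[I-]
Why: In this catalytic asymmetric Corey–Chaykovsky epoxidation, the heterobimetallic binaphthoxide binds ketone and ylide and tells CH3 from the CH2CH2R arm of methyl ketones (typically >90% ee), which sets C1 as R while the vinyl bromide stays inert.

**Step 4**
Reactants: 8 (R)-2-(3-bromo-4-methylpent-3-en-1-yl)-2-methyloxirane; 9 1-propynyllithium; 10 3-methylbut-2-enoyl chloride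
Product: 12 (5R)-8-bromo-5,9-dimethyldec-8-en-2-yn-5-yl 3-methylbut-2-enoate, via lithium alkoxide 11 (not isolated)
Conditions: 9 (1.2 equiv), THF–DMPU 4:1, 0 °C → rt; then 10 (1.5 equiv), −78 → 0 °C
Reagents that add atoms: none
Why: SN2 epoxide opening by the acetylide at the unhindered CH2 (C2) leaves the C1–O bond and its configuration untouched, and the tertiary alkoxide 11 is acylated in the same flask, which avoids a separate esterification of a hindered tertiary alcohol.

**Step 5**
Reactants: 12 (5R)-8-bromo-5,9-dimethyldec-8-en-2-yn-5-yl 3-methylbut-2-enoate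
Product: 14 TBS silyl ketene acetal of 12 (1-alkoxy-1-silyloxy-3-methylbuta-1,3-diene), via lithium dienolate 13 (not isolated)
Conditions: LDA, THF–DMPU, −78 °C; TBSCl, −78 °C → rt; pentane extraction
Reagents that add atoms: tert-butyldimethylsilyl chloride, CC(C)(C)[Si](C)(C)Cl
Why: Kinetic γ-deprotonation of the senecioate and O-silylation of the extended enolate 13 (silyl ketene acetal formation) is standard, the alkyne and vinyl bromide have no competing acidity, and the ketene acetal geometry does not matter later.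

**Step 6**
Reactants: 15 α-methylene-γ-butyrolactone
Product: 16 (S)-3-methyldihydrofuran-2(3H)-one
Conditions: H2 (100 bar), [RuCl2((R)-BINAP)]2·NEt3 0.5 mol %, CH2Cl2, 50 °C
Reagents that add atoms: none
Why: Ru–BINAP asymmetric hydrogenation of the exocyclic α-methylene lactone (carbonyl-directed, about 95% ee) sets the methyl-bearing centre C5 as S.

**Step 7**
Reactants: 16 (S)-3-methyldihydrofuran-2(3H)-one
Product: 18 (S)-3-methylpent-4-yn-1-ol, via lactol 17 (not isolated)
Conditions: DIBAL-H (1.05 equiv), CH2Cl2, −78 °C; then MeOH, K2CO3, Bestmann–Ohira reagent, −78 °C → rt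
Reagents that add atoms: dimethyl (1-diazo-2-oxopropyl)phosphonate, COP(=O)(OC)C(=[N+]=[N-])C(C)=O
Why: Partial DIBAL-H reduction stops at lactol 17, whose open hydroxy-aldehyde form undergoes Ohira–Bestmann (Seyferth–Gilbert) homologation under K2CO3/MeOH mild enough not to epimerise C5.

**Step 8**
Reactants: 18 (S)-3-methylpent-4-yn-1-ol
Product: 20 (S)-3-methylhex-4-yn-1-ol, via dilithio dianion 19 (not isolated)
Conditions: nBuLi (2.1 equiv), THF, −78 → −20 °C; MeI (1.05 equiv), DMPU, −78 °C → rt
Reagents that add atoms: iodomethane, CI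
Why: Alkylation of dianion 19 is C-selective because the acetylide carbon is far more nucleophilic towards MeI than the lithium alkoxide, and it gives the methyl cap needed for alkyne metathesis.

**Step 9**
Reactants: 20 (S)-3-methylhex-4-yn-1-ol
Product: 21 (S)-3-methylhex-4-ynal
Conditions: TEMPO 10 mol %, PhI(OAc)2, CH2Cl2, rt
Reagents that add atoms: none
Why: TEMPO/PhI(OAc)2 (oxoammonium) oxidation stops at the aldehyde, and C5 is β to the carbonyl so it cannot epimerise.

**Step 10**
Reactants: 14 TBS silyl ketene acetal of 12; 21 (S)-3-methylhex-4-ynal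
Product: 23 (5R)-8-bromo-5,9-dimethyldec-8-en-2-yn-5-yl (2E,5R,7S)-5-hydroxy-3,7-dimethyldec-2-en-8-ynoate, via trichlorosilyl aldolate 22 (not isolated)
Conditions: SiCl4 (1.1 equiv), (S,S)-binaphthyldiamine-derived bisphosphoramide 5 mol %, iPr2NEt 10 mol %, CH2Cl2, −78 °C; sat. aq NaHCO3
Reagents that add atoms: none
Why: In this catalytic enantioselective vinylogous Mukaiyama aldol (chiral Lewis base-activated SiCl4), the bulky tertiary-alkoxy/OTBS terminus blocks the α-carbon so only the γ-CH2 (C8) attacks, the catalyst directs it to the Si face of the aldehyde to set C7 as R regardless of the remote C5 centre, and reaction through the s-trans dienolate gives the E-enoate, which cannot lactonise.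

**Step 11**
Reactants: 23 diyne hydroxy ester
Product: 24 (3E,6R,8S,12R)-12-(3-bromo-4-methylpent-3-en-1-yl)-6-hydroxy-4,8,12-trimethyl-1-oxacyclododec-3-en-9-yn-2-one
Conditions: Mo alkylidyne bearing a tripodal silanolate ligand 10 mol %, 5 Å MS, toluene (2 mM), 60 °C
Reagents that add atoms: none
Why: Ring-closing alkyne metathesis of the two methyl-capped alkynes is driven by trapping of but-2-yne in the sieves, 12-membered enoate cycloalkynes are within its range, the catalyst leaves the alkenes, vinyl bromide, ester and secondary OH alone, and no stereocentre is touched.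

**Step 12**
Reactants: 24 cycloalkyne lactone
Product: 25 (1Z,4R,7E,10R,12S)-4-(3-bromo-4-methylpent-3-en-1-yl)-4,8,12-trimethyl-5,13-dioxabicyclo[8.2.1]trideca-1,7-dien-6-one
Conditions: [(JohnPhos)Au(MeCN)]SbF6 3 mol %, 2,6-di-tert-butylpyridine 6 mol %, 4 Å MS, CH2Cl2, 0 °C; Et3N-deactivated silica
Reagents that add atoms: none
Why: In this gold(I)-catalysed alkynol cycloisomerisation (transannular 5-exo-dig hydroalkoxylation), anti-oxyauration then protodeauration places O and C2 cis (Z enol ether), attack at C4 is favoured by the 5-exo geometry, by the inductive pull of the C1 acyloxy group and by the smaller ring that 6-endo closure would need, and C5 and C7 end up trans on the THF ring.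

**Step 13**
Reactants: 25 bridged enol ether lactone
Product: 29 (1Z,4R,9E,12R,14S)-4,10,14-trimethyl-8-oxo-7-(propan-2-ylidene)-15-oxabicyclo[10.2.1]pentadeca-1,9-dien-4-yl acetate, via vinyllithium 26 (not isolated), via bridged lactolate 27 (not isolated), via ring-expanded alkoxide 28 (not isolated)
Conditions: tBuLi (2.1 equiv), THF/Et2O/pentane 4:1:1, −95 → −78 °C, 15 min; → −20 °C, 30 min; Ac2O (3 equiv), −20 °C → rt
Reagents that add atoms: acetic anhydride, CC(=O)OC(C)=O
Why: Proposed new method: a side-chain-insertion ring expansion of a macrolactone to a carbocycle by anionic O→C acyl transfer with acetate capture, in which Br/Li exchange at the vinyl bromide outruns attack of tBuLi on the hindered tertiary-alkyl β,β-disubstituted enoate, vinyllithium 26 sits 1,5 to the lactone carbonyl and closes through a six-membered transition state to lactolate 27 (C11–C12 bond), 27 can only collapse by breaking the endocyclic C11–O bond (driven by strain release, the cross-conjugated dienone and A1,3 strain of the isopropylidene in 27) so three carbons enter the ring and the oxygen leaves it (12 → 14), Ac2O traps alkoxide 28 irreversibly and drains any hemiketal equilibrium, and C1 keeps its configuration because the C1–O bond is never broken; the closest known reaction types are Parham-type halogen–metal-exchange cyclisations onto esters, anionic homo-Fries O→C acyl shifts and SmI2-mediated intramolecular nucleophilic acyl substitution of halo esters, none of them shown on a macrolactone with a vinyllithium.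

**Step 14**
Reactants: 29 dienone acetate
Product: 30 CNP0162736.1 (29 with C9=C10 as the trans epoxide; working numbering 1R,3Z,5S,7R,9S,10R)
Conditions: TBHP (5.5 M in decane, 1.3 equiv), DBU (1.0 equiv), CH2Cl2, 0 °C → rt
Reagents that add atoms: tert-butyl hydroperoxide, CC(C)(C)OO
Why: In this Weitz–Scheffer nucleophilic epoxidation, tBuOO− adds only to the electron-poor enone (the enol ether is inert and the tetrasubstituted, twisted C12 isopropylidene enone is much slower), the E alkene gives the trans epoxide, and attack on the outer face of C9=C10, which stands perpendicular to the ring with its inner face blocked by the oxa-bridge in the rotamer that keeps the C9 methyl away from the THF ring, is expected to give 9S,10R.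

**Compound list**
1 | 3-methylbuta-1,2-diene | CC(C)=C=C | starting material
2 | 2,3-dibromo-3-methylbut-1-ene | C=C(Br)C(C)(C)Br | intermediate
3 | 1,2-dibromo-3-methylbut-2-ene | BrCC(Br)=C(C)C | intermediate
4 | acetone N,N-dimethylhydrazone | CC(C)=NN(C)C | starting material
5 | lithiated acetone N,N-dimethylhydrazone | [Li]CC(C)=NN(C)C | intermediate
6 | 5-bromo-6-methylhept-5-en-2-one N,N-dimethylhydrazone | CC(CCC(Br)=C(C)C)=NN(C)C | intermediate
7 | 5-bromo-6-methylhept-5-en-2-one | CC(=O)CCC(Br)=C(C)C | intermediate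
8 | (R)-2-(3-bromo-4-methylpent-3-en-1-yl)-2-methyloxirane | C[C@@]1(CCC(Br)=C(C)C)CO1 | intermediate
9 | 1-propynyllithium | [Li]C#CC | starting material
10 | 3-methylbut-2-enoyl chloride | CC(C)=CC(=O)Cl | starting material
11 | lithium (5R)-8-bromo-5,9-dimethyldec-8-en-2-yn-5-olate | [Li]O[C@@](CCC(Br)=C(C)C)(C)CC#CC | intermediate
12 | (5R)-8-bromo-5,9-dimethyldec-8-en-2-yn-5-yl 3-methylbut-2-enoate | CC(C)=CC(=O)O[C@@](CCC(Br)=C(C)C)(C)CC#CC | intermediate
13 | lithium dienolate of 12 | C=C(C)C=C(O[Li])O[C@@](CCC(Br)=C(C)C)(C)CC#CC | intermediate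
14 | 1-{[(5R)-8-bromo-5,9-dimethyldec-8-en-2-yn-5-yl]oxy}-1-(tert-butyldimethylsilyloxy)-3-methylbuta-1,3-diene | C=C(C)C=C(O[Si](C)(C)C(C)(C)C)O[C@@](CCC(Br)=C(C)C)(C)CC#CC | intermediate
15 | α-methylene-γ-butyrolactone | C=C1CCOC1=O | starting material
16 | (S)-3-methyldihydrofuran-2(3H)-one | C[C@H]1CCOC1=O | intermediate
17 | (3S)-3-methyltetrahydrofuran-2-ol (anomers) | C[C@H]1CCOC1O | intermediate
18 | (S)-3-methylpent-4-yn-1-ol | C#C[C@@H](C)CCO | intermediate
19 | dilithio derivative of 18 (alkynide and alkoxide) | [Li]C#C[C@@H](C)CCO[Li] | intermediate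
20 | (S)-3-methylhex-4-yn-1-ol | CC#C[C@@H](C)CCO | intermediate
21 | (S)-3-methylhex-4-ynal | CC#C[C@@H](C)CC=O | intermediate
22 | O-trichlorosilyl ether of 23 | O=C(/C=C(C)/C[C@H](O[Si](Cl)(Cl)Cl)C[C@H](C)C#CC)O[C@@](CCC(Br)=C(C)C)(C)CC#CC | intermediate
23 | (5R)-8-bromo-5,9-dimethyldec-8-en-2-yn-5-yl (2E,5R,7S)-5-hydroxy-3,7-dimethyldec-2-en-8-ynoate | O=C(/C=C(C)/C[C@H](O)C[C@H](C)C#CC)O[C@@](CCC(Br)=C(C)C)(C)CC#CC | intermediate
24 | (3E,6R,8S,12R)-12-(3-bromo-4-methylpent-3-en-1-yl)-6-hydroxy-4,8,12-trimethyl-1-oxacyclododec-3-en-9-yn-2-one | O=C1O[C@@](CCC(Br)=C(C)C)(C)CC#C[C@@H](C)C[C@@H](O)C/C(C)=C/1 | intermediate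
25 | (1Z,4R,7E,10R,12S)-4-(3-bromo-4-methylpent-3-en-1-yl)-4,8,12-trimethyl-5,13-dioxabicyclo[8.2.1]trideca-1,7-dien-6-one | O=C1O[C@@](CCC(Br)=C(C)C)(C)C/C=C2\O[C@H](C[C@@H]2C)C/C(C)=C/1 | intermediate
26 | vinyllithium from 25 (Li in place of Br at C12) | O=C1O[C@@](CCC([Li])=C(C)C)(C)C/C=C2\O[C@H](C[C@@H]2C)C/C(C)=C/1 | intermediate
27 | bridged lithium lactolate (C11–C12 formed, C11–O–C1 still intact) | [Li]OC12O[C@@](CCC1=C(C)C)(C)C/C=C3\O[C@H](C[C@@H]3C)C/C(C)=C/2 | intermediate
28 | lithium C1 alkoxide of the ring-expanded 14-membered dienone | [Li]O[C@@]1(C)C/C=C2\O[C@H](C[C@@H]2C)C/C(C)=C/C(=O)C(=C(C)C)CC1 | intermediate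
29 | (1Z,4R,9E,12R,14S)-4,10,14-trimethyl-8-oxo-7-(propan-2-ylidene)-15-oxabicyclo[10.2.1]pentadeca-1,9-dien-4-yl acetate | CC(=O)O[C@@]1(C)C/C=C2\O[C@H](C[C@@H]2C)C/C(C)=C/C(=O)C(=C(C)C)CC1 | intermediate
30 | CNP0162736.1 (working numbering 1R,3Z,5S,7R,9S,10R) | CC(=O)O[C@@]1(C)C/C=C2\O[C@H](C[C@@H]2C)C[C@]2(C)O[C@H]2C(=O)C(=C(C)C)CC1 | target

**Step count**
- Total: 14 steps.
- Longest linear sequence: 10 steps (steps 1–5, then 10–14).

**Three steps most likely to fail**

**Step 13 (the proposed ring expansion).**
- Risks: tBuLi or the vinyllithium may add to the enoate or γ-deprotonate it, or the lactolate may not open.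
- The fallback uses known chemistry, sets out from 25 and returns at 29.
- DIBAL-H (CH2Cl2, −78 °C, Rochelle work-up) cleaves the lactone reductively to the seco diol F1.
- MnO2 oxidises only its primary allylic alcohol to the (E)-hydroxy enal F2.
- Ac2O/DMAP/Et3N acetylates the tertiary alcohol to the acetoxy enal F3.
- An intramolecular Nozaki–Hiyama–Kishi reaction (CrCl2, cat. NiCl2, DMSO/THF, high dilution) joins the vinyl bromide carbon C12 to the aldehyde C11 and gives the 14-membered bis-allylic alcohol F4 as C11 epimers.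
- Dess–Martin periodinane/NaHCO3 converges both epimers on 29.

**Step 12 (transannular gold cyclisation in the strained lactone).**
- Risks: strain of the bridged product, 6-endo closure, or isomerisation of the enol ether.
- The fallback sets out from 24 and returns at 29. It postpones THF closure until the ring has been enlarged.
- TESCl/imidazole gives the silyl ether F5.
- tBuLi, used as in step 13, gives the vinyllithium F6. This closes to the lactolate F7, which opens to the alkoxide F8.
- Ac2O then gives the 14-membered cycloalkynyl dienone acetate F9.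
- HF·pyridine buffered with pyridine frees the alkynol F10.
- The same gold catalyst closes the Z-alkylidene THF transannularly in the relaxed 14-membered ring to give 29.

**Step 14 (facial and site selectivity of the epoxidation).**
- Risks: attack on the wrong face, or epoxidation of the isopropylidene enone.
- The fallback sets out from 29 and returns at 30. It replaces substrate control by reagent control.
- (S)-Me-CBS/catecholborane (toluene, −78 °C) reduces the ketone to the (11R)-bis-allylic alcohol F11.
- Sharpless asymmetric epoxidation with L-(+)-DIPT, Ti(OiPr)4, TBHP and 4 Å MS (CH2Cl2, −20 °C) is the matched pair here. It follows the same facial sense as an (E)-3-methyl-2-alken-1-ol of the geraniol type.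
- It epoxidises only the E-trisubstituted allylic alkene and gives the epoxy alcohol F12.
- Dess–Martin periodinane/NaHCO3 then gives 30.

**Further compounds**
F1 | step 13 | seco diol (tertiary C1 alcohol and primary C11 allylic alcohol, THF enol ether intact) | O[C@@](CCC(Br)=C(C)C)(C)C/C=C1\O[C@H](C[C@@H]1C)C/C(C)=C/CO
F2 | step 13 | (E)-hydroxy enal | O[C@@](CCC(Br)=C(C)C)(C)C/C=C1\O[C@H](C[C@@H]1C)C/C(C)=C/C=O
F3 | step 13 | acetoxy enal | CC(=O)O[C@@](CCC(Br)=C(C)C)(C)C/C=C1\O[C@H](C[C@@H]1C)C/C(C)=C/C=O
F4 | step 13 | 14-membered bis-allylic alcohol (C11 epimers) | CC(=O)O[C@@]1(C)C/C=C2\O[C@H](C[C@@H]2C)C/C(C)=C/C(O)C(=C(C)C)CC1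
F5 | step 12 | triethylsilyl ether of 24 | O=C1O[C@@](CCC(Br)=C(C)C)(C)CC#C[C@@H](C)C[C@@H](O[Si](CC)(CC)CC)C/C(C)=C/1
F6 | step 12 | vinyllithium from F5 | O=C1O[C@@](CCC([Li])=C(C)C)(C)CC#C[C@@H](C)C[C@@H](O[Si](CC)(CC)CC)C/C(C)=C/1
F7 | step 12 | lithium lactolate from F6 | [Li]OC12O[C@@](CCC1=C(C)C)(C)CC#C[C@@H](C)C[C@@H](O[Si](CC)(CC)CC)C/C(C)=C/2
F8 | step 12 | ring-expanded lithium alkoxide from F7 | [Li]O[C@@]1(C)CC#C[C@@H](C)C[C@@H](O[Si](CC)(CC)CC)C/C(C)=C/C(=O)C(=C(C)C)CC1
F9 | step 12 | 14-membered cycloalkynyl dienone acetate, C7 TES ether | CC(=O)O[C@@]1(C)CC#C[C@@H](C)C[C@@H](O[Si](CC)(CC)CC)C/C(C)=C/C(=O)C(=C(C)C)CC1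
F10 | step 12 | 14-membered cycloalkynyl dienone acetate, free C7 alcohol | CC(=O)O[C@@]1(C)CC#C[C@@H](C)C[C@@H](O)C/C(C)=C/C(=O)C(=C(C)C)CC1
F11 | step 14 | (11R)-bis-allylic alcohol from 29 | CC(=O)O[C@@]1(C)C/C=C2\O[C@H](C[C@@H]2C)C/C(C)=C/[C@@H](O)C(=C(C)C)CC1
F12 | step 14 | (9S,10S,11S)-9,10-epoxy-11-ol | CC(=O)O[C@@]1(C)C/C=C2\O[C@H](C[C@@H]2C)C[C@]2(C)O[C@H]2[C@@H](O)C(=C(C)C)CC1
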